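**Strategy.** The target is a 21-membered oxacyclophane: a diaryl ether joins ring A (resorcinol-type) to ring B (hydroquinone-type), and an unfunctionalised fourteen-carbon tether closes the ring. The route rests on cutting the C3–C4 bond of that tether, with C1 the benzylic carbon on ring B. Because C3 and C4 are plain methylenes, a sulfone can sit between them. One Ramberg–Bäcklund operation then forms C3=C4, expels SO2 and contracts a 22-membered thiamacrocycle to the 21-membered ring. The precursor is the tri-O-methyl macrocyclic sulfone 18, ring B–(CH2)3–SO2–(CH2)11–ring A. Its three-carbon arm comes from a Claisen-installed allyl group, and its ring is closed through sulfur.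

Key step: step 11

Assumption: alkene 21 is expected as an E/Z mixture; the Z isomer is drawn, and the geometry is erased in step 12. The target has no stereocentre.

Step 1
Reactants: 1 undec-10-en-1-ol; 2 3-bromo-5-methoxyphenol
Product: 4 alkylated phenol 3-(11-hydroxyundecyl)-5-methoxyphenol, via B-alkyl-9-BBN borane 3 (not isolated)
Conditions: 1, 9-BBN (2.2 equiv), THF, 0 °C to rt; then 2, PdCl2(dppf) (5 mol %), 3 M aq NaOH, THF/DMF, 65 °C
Reagents that add atoms: none
Why: Anti-Markovnikov hydroboration of the terminal alkene followed by B-alkyl Suzuki–Miyaura coupling should join the primary alkyl group to the aryl bromide, whose two meta oxygen substituents do not slow oxidative addition; the extra equivalent of 9-BBN is taken up by the hydroxyl as a borinate that the aqueous base hydrolyses.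

Step 2
Reactants: 4 3-(11-hydroxyundecyl)-5-methoxyphenol; 5 2-fluoro-4-methoxybenzaldehyde
Product: 6 diaryl ether 2-[3-(11-hydroxyundecyl)-5-methoxyphenoxy]-4-methoxybenzaldehyde
Conditions: K2CO3, DMF, 120 °C
Reagents that add atoms: none
Why: Nucleophilic aromatic substitution (SNAr): the phenoxide of 4 should displace the fluoride activated by the ortho formyl group, while K2CO3 does not ionise the aliphatic hydroxyl.

Step 3
Reactants: 6 2-[3-(11-hydroxyundecyl)-5-methoxyphenoxy]-4-methoxybenzaldehyde
Product: 8 phenol 2-[3-(11-hydroxyundecyl)-5-methoxyphenoxy]-4-methoxyphenol, via aryl formate 7 (not isolated)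
Conditions: mCPBA, CH2Cl2, 0 °C to rt; then K2CO3 (cat.), MeOH, rt
Reagents that add atoms: mCPBA (3-chloroperoxybenzoic acid), OOC(=O)c1cccc(Cl)c1
Why: Baeyer–Villiger (Dakin-type) oxidation: the electron-rich aryl group (para-methoxy, ortho-aryloxy) should migrate in preference to hydride to give the formate, which mild methanolysis cleaves to the phenol.

Step 4
Reactants: 8 2-[3-(11-hydroxyundecyl)-5-methoxyphenoxy]-4-methoxyphenol; 9 allyl bromide
Product: 10 allyl ether 11-{3-[2-(allyloxy)-5-methoxyphenoxy]-5-methoxyphenyl}undecan-1-ol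
Conditions: K2CO3, acetone, reflux
Reagents that add atoms: none
Why: Williamson O-allylation: only the phenol is ionised by K2CO3, so the primary alcohol should stay free.

Step 5
Reactants: 10 11-{3-[2-(allyloxy)-5-methoxyphenoxy]-5-methoxyphenyl}undecan-1-ol
Product: 12 allylphenol 2-allyl-6-[3-(11-hydroxyundecyl)-5-methoxyphenoxy]-4-methoxyphenol, via ortho-dienone 11 (not isolated)
Conditions: N,N-diethylaniline, 190 °C, argon
Reagents that add atoms: none
Why: Aromatic Claisen rearrangement ([3,3]-sigmatropic shift): one ortho carbon of ring B carries the aryloxy group and the para carbon carries methoxy, so the allyl group can settle only on C6, the carbon that bears the tether in the target, after which the dienone tautomerises to the phenol.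

Step 6
Reactants: 12 2-allyl-6-[3-(11-hydroxyundecyl)-5-methoxyphenoxy]-4-methoxyphenol
Product: 13 trimethyl ether 11-[3-(3-allyl-2,5-dimethoxyphenoxy)-5-methoxyphenyl]undecan-1-ol
Conditions: MeI, K2CO3, DMF, rt
Reagents that add atoms: iodomethane, CI
Why: Williamson methylation of the phenoxide; capping this hindered para-methoxyphenol removes a radical-chain inhibitor before the thiol–ene step and a site for difluorocarbene attack in the key step, and places all three phenols under one protecting group.

Step 7
Reactants: 13 11-[3-(3-allyl-2,5-dimethoxyphenoxy)-5-methoxyphenyl]undecan-1-ol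
Product: 14 thioacetate S-{11-[3-(3-allyl-2,5-dimethoxyphenoxy)-5-methoxyphenyl]undecyl} ethanethioate
Conditions: PPh3, DIAD, AcSH, THF, 0 °C to rt, dark, argon
Reagents that add atoms: thioacetic acid, CC(=O)S
Why: Mitsunobu thioesterification: the acidic thioacid should displace the activated primary alcohol by SN2, and exclusion of light and oxygen suppresses radical addition of the thioacid to the allyl group.

Step 8
Reactants: 14 S-{11-[3-(3-allyl-2,5-dimethoxyphenoxy)-5-methoxyphenyl]undecyl} ethanethioate
Product: 15 thiol 11-[3-(3-allyl-2,5-dimethoxyphenoxy)-5-methoxyphenyl]undecane-1-thiol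
Conditions: HCl (1.25 M in MeOH), degassed, 50 °C
Reagents that add atoms: none
Why: Acid-catalysed methanolysis (transesterification) of the thioester should free the thiol without forming a thiolate, which keeps disulfide formation low; the allylarene and the aryl ethers are inert.

Step 9
Reactants: 15 11-[3-(3-allyl-2,5-dimethoxyphenoxy)-5-methoxyphenyl]undecane-1-thiol
Product: 16 22-membered macrocyclic sulfide (ring B–(CH2)3–S–(CH2)11–ring A, three methoxy groups)
Conditions: DMPA (2,2-dimethoxy-2-phenylacetophenone, 0.2 equiv), hν 365 nm, degassed EtOAc, 1 mM, rt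
Reagents that add atoms: none
Why: Radical thiol–ene reaction (anti-Markovnikov hydrothiolation): the photogenerated thiyl radical should add to the terminal carbon of the allyl group in a 22-endo-trig closure, favoured by high dilution and by the reversibility of thiyl addition, and the carbon radical is quenched by S–H transfer.

Step 10
Reactants: 16 22-membered macrocyclic sulfide
Product: 18 22-membered macrocyclic sulfone, via sulfoxide 17 (not isolated)
Conditions: mCPBA (2.5 equiv), CH2Cl2, 0 °C to rt
Reagents that add atoms: mCPBA (3-chloroperoxybenzoic acid), OOC(=O)c1cccc(Cl)c1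
Why: Peracid oxidation of the sulfide should pass through the sulfoxide to the sulfone, the electron-rich arenes and ethers being untouched at this temperature.

Step 11
Reactants: 18 22-membered macrocyclic sulfone
Product: 21 21-membered macrocyclic alkene (C3=C4), via alpha-bromo sulfone 19 (not isolated), via episulfone 20 (not isolated)
Conditions: KOH/Al2O3, CBr2F2, t-BuOH/CH2Cl2, 5 °C to rt
Reagents that add atoms: none
Why: Ramberg–Bäcklund reaction in its one-flask form with in situ halogenation: KOH deprotonates one α-methylene of 18, the carbanion takes Br+ from CBr2F2 to give 19, deprotonation at the α′ carbon and intramolecular 1,3-displacement of bromide (3-exo-tet) close episulfone 20, and cheletropic loss of SO2 leaves the C3=C4 double bond. The closest known reaction type is the Ramberg–Bäcklund contraction of macrocyclic dialkyl and dibenzyl sulfones to cycloalkenes and cyclophanes. The 21-membered ring is not closed end to end; it arises by contraction of the preformed 22-membered ring through the transient three-membered episulfone, so no macrocyclisation entropy is paid here. No stereocentre is created, and the alkene geometry (an E/Z mixture is expected) does not matter because step 12 removes it. The step needs only mono-halogenation, since bromination at either α-carbon leads to the same episulfone; the substrate secures chemoselectivity because the two sulfone α-methylenes are its only appreciably acidic C–H bonds and the aryl ethers are inert to KOH and to difluorocarbene, while the supported base and a limited charge of CBr2F2 keep a second bromination slower than episulfone closure.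

Step 12
Reactants: 21 21-membered macrocyclic alkene
Product: 22 saturated 21-membered macrocycle (tri-O-methyl ether of the target)
Conditions: H2 (1 atm), 10% Pd/C, EtOAc, rt
Reagents that add atoms: none
Why: Heterogeneous catalytic hydrogenation should saturate the only C=C bond, both geometries giving the same product, and leave the aryl ethers intact.

Step 13
Reactants: 22 saturated 21-membered macrocycle
Product: 24 target triphenol CNP0393720.0, via tris(dibromoboryl) ether 23 (not isolated)
Conditions: BBr3 (6 equiv), CH2Cl2, −78 °C to rt; then H2O, 0 °C, argon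
Reagents that add atoms: none
Why: Lewis-acid ether cleavage: BBr3 coordinates each methoxy oxygen and bromide removes the methyl group by SN2, the diaryl ether being inert; hydrolysis of the aryloxyboron bromides should give the triphenol, handled under argon because the hydroquinone ring B is air-sensitive.

**Compound list**

1 | undec-10-en-1-ol | OCCCCCCCCCC=C | starting material
2 | 3-bromo-5-methoxyphenol | COc1cc(O)cc(Br)c1 | starting material
3 | 11-(9-borabicyclo[3.3.1]nonan-9-yl)undecan-1-ol | OCCCCCCCCCCCB1C2CCCC1CCC2 | intermediate (not isolated)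
4 | 3-(11-hydroxyundecyl)-5-methoxyphenol | COc1cc(O)cc(CCCCCCCCCCCO)c1 | intermediate
5 | 2-fluoro-4-methoxybenzaldehyde | COc1ccc(C=O)c(F)c1 | starting material
6 | 2-[3-(11-hydroxyundecyl)-5-methoxyphenoxy]-4-methoxybenzaldehyde | COc1ccc(C=O)c(Oc2cc(OC)cc(CCCCCCCCCCCO)c2)c1 | intermediate
7 | 2-[3-(11-hydroxyundecyl)-5-methoxyphenoxy]-4-methoxyphenyl formate | COc1ccc(OC=O)c(Oc2cc(OC)cc(CCCCCCCCCCCO)c2)c1 | intermediate (not isolated)
8 | 2-[3-(11-hydroxyundecyl)-5-methoxyphenoxy]-4-methoxyphenol | COc1ccc(O)c(Oc2cc(OC)cc(CCCCCCCCCCCO)c2)c1 | intermediate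
9 | allyl bromide | C=CCBr | starting material
10 | 11-{3-[2-(allyloxy)-5-methoxyphenoxy]-5-methoxyphenyl}undecan-1-ol | COc1ccc(OCC=C)c(Oc2cc(OC)cc(CCCCCCCCCCCO)c2)c1 | intermediate
11 | 6-allyl-2-[3-(11-hydroxyundecyl)-5-methoxyphenoxy]-4-methoxycyclohexa-2,4-dien-1-one (racemic at C6) | C=CCC1C=C(OC)C=C(Oc2cc(OC)cc(CCCCCCCCCCCO)c2)C1=O | intermediate (not isolated)
12 | 2-allyl-6-[3-(11-hydroxyundecyl)-5-methoxyphenoxy]-4-methoxyphenol | C=CCc1cc(OC)cc(Oc2cc(OC)cc(CCCCCCCCCCCO)c2)c1O | intermediate
13 | 11-[3-(3-allyl-2,5-dimethoxyphenoxy)-5-methoxyphenyl]undecan-1-ol | C=CCc1cc(OC)cc(Oc2cc(OC)cc(CCCCCCCCCCCO)c2)c1OC | intermediate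
14 | S-{11-[3-(3-allyl-2,5-dimethoxyphenoxy)-5-methoxyphenyl]undecyl} ethanethioate | C=CCc1cc(OC)cc(Oc2cc(OC)cc(CCCCCCCCCCCSC(C)=O)c2)c1OC | intermediate
15 | 11-[3-(3-allyl-2,5-dimethoxyphenoxy)-5-methoxyphenyl]undecane-1-thiol | C=CCc1cc(OC)cc(Oc2cc(OC)cc(CCCCCCCCCCCS)c2)c1OC | intermediate
16 | 22-membered macrocyclic sulfide, ring B–(CH2)3–S–(CH2)11–ring A, tri-O-methyl | COc1cc2cc(c1)Oc1cc(OC)cc(c1OC)CCCSCCCCCCCCCCC2 | intermediate
17 | corresponding macrocyclic sulfoxide (racemic at sulfur) | COc1cc2cc(c1)Oc1cc(OC)cc(c1OC)CCCS(=O)CCCCCCCCCCC2 | intermediate (not isolated)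
18 | 22-membered macrocyclic sulfone, ring B–(CH2)3–SO2–(CH2)11–ring A, tri-O-methyl | COc1cc2cc(c1)Oc1cc(OC)cc(c1OC)CCCS(=O)(=O)CCCCCCCCCCC2 | intermediate
19 | α-bromo sulfone (racemic; drawn brominated at C3, the C4-bromo isomer converges) | COc1cc2cc(c1)Oc1cc(OC)cc(c1OC)CCC(Br)S(=O)(=O)CCCCCCCCCCC2 | intermediate (not isolated)
20 | episulfone (thiirane 1,1-dioxide spanning C3 and C4; cis/trans mixture) | COc1cc2cc(c1)Oc1cc(OC)cc(c1OC)CCC1C(CCCCCCCCCC2)S1(=O)=O | intermediate (not isolated)
21 | 21-membered macrocyclic alkene with C3=C4 (Z drawn, E/Z mixture expected) | COc1cc2cc(c1)Oc1cc(OC)cc(c1OC)CC/C=C\CCCCCCCCCC2 | intermediate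
22 | saturated 21-membered macrocycle, tri-O-methyl ether of the target | COc1cc2cc(c1)Oc1cc(OC)cc(c1OC)CCCCCCCCCCCCCC2 | intermediate
23 | tris(dibromoboryl) ether of the target | BrB(Br)Oc1cc2cc(c1)Oc1cc(OB(Br)Br)cc(c1OB(Br)Br)CCCCCCCCCCCCCC2 | intermediate (not isolated)
24 | CNP0393720.0, macrocyclic diaryl ether triphenol (no stereocentre) | Oc1cc2cc(c1)Oc1cc(O)cc(c1O)CCCCCCCCCCCCCC2 | target

**Step count.** Total: 13 steps. Longest linear sequence: 13 steps (1 and 2 to 24).

**Steps most likely to fail**

Step 11. Bromination of the unactivated dialkyl sulfone on the supported base may be slow. A second bromination may overtake episulfone closure, or difluorocarbene may be trapped by the new alkene. The fallback leaves the sulfur route at alcohol 13 and closes the ring by olefin metathesis, returning at 22. Iodination of 13 (I2, PPh3, imidazole, CH2Cl2, 0 °C) should give 1-allyl-3-[3-(11-iodoundecyl)-5-methoxyphenoxy]-2,5-dimethoxybenzene F1. Copper-catalysed coupling with vinylmagnesium bromide (CuI cat., THF/DMPU, −20 °C to rt) should lengthen the arm by two carbons to 1-allyl-2,5-dimethoxy-3-[3-methoxy-5-(tridec-12-en-1-yl)phenoxy]benzene F2. Ring-closing metathesis with the second-generation Grubbs catalyst (CH2Cl2, 1 mM, 40 °C) should then close the 21-membered ring directly as the C2=C3 macrocyclic alkene F3 (E/Z mixture) with loss of ethene. Hydrogenation under the conditions of step 12 converts F3 into 22.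

Step 9. Intermolecular thiol–ene chain growth and oxidative disulfide coupling may outrun ring closure, and thiyl radicals may shift the allyl double bond into conjugation. The fallback sets out from 13 and closes the ring by a polar S-alkylation, returning at 16. Radical addition of thioacetic acid to the allyl group (AcSH, AIBN, toluene, 80 °C) should give S-(3-{3-[3-(11-hydroxyundecyl)-5-methoxyphenoxy]-2,5-dimethoxyphenyl}propyl) ethanethioate F4. Mesylation (MsCl, Et3N, CH2Cl2, 0 °C) should give the thioacetate mesylate F5. Slow addition of F5 to Cs2CO3 in degassed DMF/MeOH at 50 °C releases the thiol mesylate F6 (not isolated), whose caesium thiolate should displace the mesylate intramolecularly to give sulfide 16.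

Step 1. The two acidic hydroxyls may consume the borane, and protodeboronation or β-hydride elimination may divert the alkylpalladium intermediate. The fallback sets out from 2 and returns at 4 without any boron chemistry. Sonogashira coupling of 2 with undec-10-yn-1-ol (OCCCCCCCCCC#C; PdCl2(PPh3)2, CuI, Et3N, DMF, 80 °C) should give 3-(11-hydroxyundec-1-yn-1-yl)-5-methoxyphenol F7. Hydrogenation of the alkyne (H2, 10% Pd/C, EtOAc, rt) then gives 4.

**Further compounds**

F1 | step 11 | 1-allyl-3-[3-(11-iodoundecyl)-5-methoxyphenoxy]-2,5-dimethoxybenzene | C=CCc1cc(OC)cc(Oc2cc(OC)cc(CCCCCCCCCCCI)c2)c1OC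
F2 | step 11 | 1-allyl-2,5-dimethoxy-3-[3-methoxy-5-(tridec-12-en-1-yl)phenoxy]benzene | C=CCc1cc(OC)cc(Oc2cc(OC)cc(CCCCCCCCCCCC=C)c2)c1OC
F3 | step 11 | 21-membered macrocyclic alkene with C2=C3 (E/Z mixture), tri-O-methyl | COc1cc2cc(c1)Oc1cc(OC)cc(c1OC)CC=CCCCCCCCCCCC2
F4 | step 9 | S-(3-{3-[3-(11-hydroxyundecyl)-5-methoxyphenoxy]-2,5-dimethoxyphenyl}propyl) ethanethioate | CC(=O)SCCCc1cc(OC)cc(Oc2cc(OC)cc(CCCCCCCCCCCO)c2)c1OC
F5 | step 9 | 11-(3-{3-[3-(acetylsulfanyl)propyl]-2,5-dimethoxyphenoxy}-5-methoxyphenyl)undecyl methanesulfonate | CC(=O)SCCCc1cc(OC)cc(Oc2cc(OC)cc(CCCCCCCCCCCOS(C)(=O)=O)c2)c1OC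
F6 | step 9 | 11-{3-[2,5-dimethoxy-3-(3-sulfanylpropyl)phenoxy]-5-methoxyphenyl}undecyl methanesulfonate (not isolated) | SCCCc1cc(OC)cc(Oc2cc(OC)cc(CCCCCCCCCCCOS(C)(=O)=O)c2)c1OC
F7 | step 1 | 3-(11-hydroxyundec-1-yn-1-yl)-5-methoxyphenol | COc1cc(O)cc(C#CCCCCCCCCCO)c1
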